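The all-E triene C7–C12, which links the C4 carbinol of the epoxycyclohexenone ring to the C13 amide on the aminocyclopentenone ring, is cut at C8–C9 and C10–C11, so that its central C9=C10 vinylene comes from a bromovinyl MIDA boronate. In one flask, a Stille coupling at C8 and then a Suzuki coupling at C11 assemble the triene and give the target directly, without touching a ring or a stereocentre. The precursor is the complete core: the C5–C6 epoxide, the free C4 hydroxyl syn to it, the C1 ketone, the finished C2 dienamide and an (E)-2-(tributylstannyl)vinyl group on C4.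

Key step: step 11

Remark on numbering: core atoms are numbered as in the target (C1 ketone, C2 amide-bearing carbon, C3, C4 carbinol, C5 and C6 epoxide carbons, C7–C13 lower chain). The target is (4R,5S,6R) with the hydroxyl syn to the epoxide oxygen.

Remark on depiction: the 2-amino-1,3-dione unit is written as its 3-hydroxy-enone tautomer. The MIDA boronate is written without its transannular N→B dative bond, which is present and is what keeps the boron inert.

Assumption: the facial sense of the phase-transfer epoxidation in step 5 is assigned by analogy with related 3-amido quinone monoketals and is to be verified on compound 9. The pseudoenantiomeric N-benzylcinchoninium chloride reverses it if needed.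

**Route**

Step 1
Reactants: 1 cyclohexanecarbaldehyde; 2 triethyl (E)-4-phosphonocrotonate
Product: 3 ethyl (2E,4E)-5-cyclohexylpenta-2,4-dienoate
Conditions: LiN(SiMe3)2, THF, −78 → 0 °C
Reagents that add atoms: none
Why: Vinylogous Horner–Wadsworth–Emmons olefination, in which the phosphonate anion reacts at the carbon next to phosphorus and should give the favoured E geometry at the new C4=C5 bond while C2=C3 stays E.

Step 2
Reactants: 3 ethyl (2E,4E)-5-cyclohexylpenta-2,4-dienoate
Product: 4 (2E,4E)-5-cyclohexylpenta-2,4-dienoic acid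
Conditions: LiOH, THF/MeOH/H2O, rt; then 1 M HCl; recrystallisation
Reagents that add atoms: lithium hydroxide, [Li+].[OH-]
Why: Ester saponification of a dienoate that has no base-sensitive group, and crystallisation of the acid should remove minor geometric isomers.

Step 3
Reactants: 4 (2E,4E)-5-cyclohexylpenta-2,4-dienoic acid; 5 2,5-dimethoxyaniline
Product: 7 (2E,4E)-5-cyclohexyl-N-(2,5-dimethoxyphenyl)penta-2,4-dienamide, via dienoyl chloride 6 (not isolated)
Conditions: (COCl)2, cat. DMF, CH2Cl2, 0 °C → rt; concentrate; then 5, pyridine, CH2Cl2, 0 °C → rt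
Reagents that add atoms: oxalyl chloride, ClC(=O)C(=O)Cl (gives the chlorine of 6; none of its atoms stays in 7)
Why: Acid chloride formation followed by N-acylation of a nucleophilic aniline, which puts the complete upper amide in place before the ring becomes electrophilic.

Step 4
Reactants: 7 (2E,4E)-5-cyclohexyl-N-(2,5-dimethoxyphenyl)penta-2,4-dienamide
Product: 8 (2E,4E)-5-cyclohexyl-N-(6,6-dimethoxy-3-oxocyclohexa-1,4-dien-1-yl)penta-2,4-dienamide
Conditions: PhI(OAc)2, MeOH, 0 °C → rt; aq. NaHCO3 work-up
Reagents that add atoms: methanol, CO; water, O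
Why: Oxidative dearomatisation of a para-dimethoxy anilide by a hypervalent iodine reagent, in which methanol adds at the methoxy-bearing carbon ortho to nitrogen and the other methoxy carbon is unmasked as the ketone, so the 3-amido quinone monoketal should form regioselectively while the electron-poor dienamide is left alone.

Step 5
Reactants: 8 (2E,4E)-5-cyclohexyl-N-(6,6-dimethoxy-3-oxocyclohexa-1,4-dien-1-yl)penta-2,4-dienamide
Product: 9 (2E,4E)-5-cyclohexyl-N-[(1R,6S)-2,2-dimethoxy-5-oxo-7-oxabicyclo[4.1.0]hept-3-en-3-yl]penta-2,4-dienamide (5S,6R in core numbering)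
Conditions: t-BuOOH, aq. NaOH, N-benzylcinchonidinium chloride, toluene, 0 °C → rt; recrystallisation
Reagents that add atoms: tert-butyl hydroperoxide, CC(C)(C)OO
Why: Weitz–Scheffer nucleophilic epoxidation under chiral phase-transfer catalysis, in which the peroxide anion attacks only the unsubstituted enone double bond (the other is deactivated by the amide nitrogen) and the chiral ammonium ion pair is expected to select the face that sets C5 and C6 together as the (5S,6R) cis-epoxide.

Step 6
Reactants: 9 the (5S,6R) epoxy ketone; 10 (E)-1,2-bis(tributylstannyl)ethene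
Product: 12 ketal-protected carbinol stannane (4S,5S,6R in core numbering; hydroxyl syn to the epoxide), via stannylvinyllithium 11 (not isolated)
Conditions: 10 (3 equiv), n-BuLi (3 equiv), THF, −78 °C; then 9, −78 °C; aq. NH4Cl
Reagents that add atoms: n-butyllithium, [Li]CCCC (gives the lithium of 11; none of its atoms stays in 12)
Why: Tin–lithium exchange gives the (E)-stannylvinyllithium, whose first equivalent deprotonates the amide N–H (protecting the dienamide as its anion) and whose next equivalent adds 1,2 to the ketone from the face opposite the epoxide oxygen, so C4 is set by the substrate with the hydroxyl syn to the epoxide and the E vinyl geometry is retained.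

Step 7
Reactants: 12 ketal-protected carbinol stannane
Product: 13 core (E)-vinylstannane with free C1 ketone (4S,5S,6R in core numbering; C4 is S only because tin raises the priority of the vinyl group, the spatial arrangement being that of the target)
Conditions: montmorillonite K10 clay (acid-treated aluminosilicate, idealised Al2Si4O10(OH)2·nH2O), moist CH2Cl2, rt
Reagents that add atoms: water, O
Why: Mild heterogeneous acid hydrolysis of the dimethyl ketal, chosen so that the C1 ketone is released without protodestannylation of the vinylstannane or ionisation of the tertiary allylic alcohol, and with no stereocentre touched.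

Step 8
Reactants: 14 cyclopentane-1,3-dione
Product: 15 2-(hydroxyimino)cyclopentane-1,3-dione
Conditions: NaNO2, aq. HCl, 0 °C
Reagents that add atoms: sodium nitrite, [Na+].[O-]N=O
Why: Electrophilic nitrosation of the enol of a 1,3-diketone at C2 followed by tautomerisation to the oxime, the classical entry to 2-amino-1,3-diones.

Step 9
Reactants: 15 2-(hydroxyimino)cyclopentane-1,3-dione
Product: 16 2-amino-3-hydroxycyclopent-2-en-1-one hydrochloride
Conditions: H2 (1 atm), Pd/C, MeOH, HCl, rt
Reagents that add atoms: hydrogen chloride, Cl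
Why: Catalytic hydrogenation of an α-oximino ketone in acid, which traps the amine as its hydrochloride, prevents self-condensation and leaves the stable 3-hydroxy-enone form.

Step 10
Reactants: 16 2-amino-3-hydroxycyclopent-2-en-1-one hydrochloride; 17 (E)-3-iodoacrylic acid
Product: 19 (E)-N-(2-hydroxy-5-oxocyclopent-1-en-1-yl)-3-iodoacrylamide, via iodoacryloyl chloride 18 (not isolated)
Conditions: 17, (COCl)2, cat. DMF, CH2Cl2, 0 °C → rt; concentrate; then 16, NaHCO3, THF/H2O, 0 °C; acidify to pH 3
Reagents that add atoms: oxalyl chloride, ClC(=O)C(=O)Cl (gives the chlorine of 18; none of its atoms stays in 19)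
Why: Schotten–Baumann N-acylation at low temperature without a tertiary amine, so that the E iodoalkene is preserved and any O-acylated material either transfers its acyl group to the neighbouring nitrogen or is cleaved on work-up.

Step 11
Reactants: 13 core (E)-vinylstannane; 19 (E)-N-(2-hydroxy-5-oxocyclopent-1-en-1-yl)-3-iodoacrylamide; 20 (E)-2-bromovinylboronic acid MIDA ester
Product: 23 target CNP0111189.1, via dienyl MIDA boronate 21 (not isolated), via dienylboronic acid 22 (not isolated)
Conditions: 13, 20 (1.05 equiv), Pd2(dba)3, P(2-furyl)3, DMF, 30 °C, dark, until 13 is consumed; then 19 (1.3 equiv), 3 M aq. K3PO4, THF, 40 °C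
Reagents that add atoms: water, O (gives the oxygen atoms of the B(OH)2 group of 22; none stays in 23)
Why: Zerovalent palladium inserts into the C–Br bond of 20, the C8–Sn bond of 13 transmetalates under neutral conditions and reductive elimination forms C8–C9 to give 21, whose tetracoordinate boron cannot transmetalate; aqueous phosphate then releases boronic acid 22 slowly, the catalyst inserts into the C–I bond of 19, the boronate transmetalates and reductive elimination forms C10–C11. The closest known reaction type is iterative cross-coupling with halovinyl MIDA boronates, here a Stille coupling followed in the same flask by a slow-release Suzuki–Miyaura coupling. No ring closes and no stereocentre is created, so C4, C5 and C6 are only carried through. The step needs chemoselectivity (one halide and one carbon–metal bond active in each phase) and retention of three E double bonds: the first is secured by the MIDA mask and by adding iodide 19 and base only after stannane 13 is consumed (otherwise 13 and 19 would couple directly), the second by the stereoretentive elementary steps. The epoxide, the tertiary allylic alcohol and the enone meet only neutral and then weakly basic conditions, and the light- and acid-sensitive triene is created in the last bond-forming event.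

**Compound list**

1 | cyclohexanecarbaldehyde | O=CC1CCCCC1 | starting material
2 | triethyl (E)-4-phosphonocrotonate | CCOC(=O)/C=C/CP(=O)(OCC)OCC | starting material
3 | ethyl (2E,4E)-5-cyclohexylpenta-2,4-dienoate | CCOC(=O)/C=C/C=C/C1CCCCC1 | intermediate
4 | (2E,4E)-5-cyclohexylpenta-2,4-dienoic acid | OC(=O)/C=C/C=C/C1CCCCC1 | intermediate
5 | 2,5-dimethoxyaniline | COc1ccc(OC)c(N)c1 | starting material
6 | (2E,4E)-5-cyclohexylpenta-2,4-dienoyl chloride | ClC(=O)/C=C/C=C/C1CCCCC1 | intermediate (not isolated)
7 | (2E,4E)-5-cyclohexyl-N-(2,5-dimethoxyphenyl)penta-2,4-dienamide | O=C(/C=C/C=C/C1CCCCC1)Nc1cc(OC)ccc1OC | intermediate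
8 | (2E,4E)-5-cyclohexyl-N-(6,6-dimethoxy-3-oxocyclohexa-1,4-dien-1-yl)penta-2,4-dienamide | O=C(/C=C/C=C/C1CCCCC1)NC1=CC(=O)C=CC1(OC)OC | intermediate
9 | (2E,4E)-5-cyclohexyl-N-[(1R,6S)-2,2-dimethoxy-5-oxo-7-oxabicyclo[4.1.0]hept-3-en-3-yl]penta-2,4-dienamide | O=C(/C=C/C=C/C1CCCCC1)NC1=CC(=O)[C@H]2O[C@H]2C1(OC)OC | intermediate
10 | (E)-1,2-bis(tributylstannyl)ethene | CCCC[Sn](CCCC)(CCCC)/C=C/[Sn](CCCC)(CCCC)CCCC | starting material
11 | (E)-2-(tributylstannyl)vinyllithium | [Li]/C=C/[Sn](CCCC)(CCCC)CCCC | intermediate (not isolated)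
12 | (2E,4E)-5-cyclohexyl-N-[(1R,5S,6S)-5-hydroxy-2,2-dimethoxy-5-[(E)-2-(tributylstannyl)ethenyl]-7-oxabicyclo[4.1.0]hept-3-en-3-yl]penta-2,4-dienamide | O=C(/C=C/C=C/C1CCCCC1)NC1=C[C@](O)(/C=C/[Sn](CCCC)(CCCC)CCCC)[C@H]2O[C@H]2C1(OC)OC | intermediate
13 | (2E,4E)-5-cyclohexyl-N-[(1R,5S,6S)-5-hydroxy-2-oxo-5-[(E)-2-(tributylstannyl)ethenyl]-7-oxabicyclo[4.1.0]hept-3-en-3-yl]penta-2,4-dienamide | O=C(/C=C/C=C/C1CCCCC1)NC1=C[C@](O)(/C=C/[Sn](CCCC)(CCCC)CCCC)[C@H]2O[C@H]2C1=O | intermediate
14 | cyclopentane-1,3-dione | O=C1CCC(=O)C1 | starting material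
15 | 2-(hydroxyimino)cyclopentane-1,3-dione | O=C1CCC(=O)C1=NO | intermediate
16 | 2-amino-3-hydroxycyclopent-2-en-1-one hydrochloride | Cl.NC1=C(O)CCC1=O | intermediate
17 | (E)-3-iodoacrylic acid | OC(=O)/C=C/I | starting material
18 | (E)-3-iodoacryloyl chloride | ClC(=O)/C=C/I | intermediate (not isolated)
19 | (E)-N-(2-hydroxy-5-oxocyclopent-1-en-1-yl)-3-iodoacrylamide | I/C=C/C(=O)NC1=C(O)CCC1=O | intermediate
20 | (E)-2-bromovinylboronic acid MIDA ester | Br/C=C/B1OC(=O)CN(C)CC(=O)O1 | starting material
21 | core (1E,3E)-dienyl MIDA boronate (4R,5S,6R in core numbering) | O=C(/C=C/C=C/C1CCCCC1)NC1=C[C@](O)(/C=C/C=C/B3OC(=O)CN(C)CC(=O)O3)[C@H]2O[C@H]2C1=O | intermediate (not isolated)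
22 | core (1E,3E)-dienylboronic acid (4R,5S,6R in core numbering) | O=C(/C=C/C=C/C1CCCCC1)NC1=C[C@](O)(/C=C/C=C/B(O)O)[C@H]2O[C@H]2C1=O | intermediate (not isolated)
23 | (2E,4E)-5-cyclohexyl-N-[(1R,5R,6S)-5-hydroxy-5-[(1E,3E,5E)-7-[(2-hydroxy-5-oxocyclopent-1-en-1-yl)amino]-7-oxohepta-1,3,5-trien-1-yl]-2-oxo-7-oxabicyclo[4.1.0]hept-3-en-3-yl]penta-2,4-dienamide | O=C(/C=C/C=C/C1CCCCC1)NC1=C[C@](O)(/C=C/C=C/C=C/C(=O)NC2=C(O)CCC2=O)[C@H]2O[C@H]2C1=O | target

**Step count and risk**

Total step count: 11. Longest linear sequence: 8 (steps 1–7 and 11); steps 8–10 form the convergent branch.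

Steps most likely to fail:

1. Step 11. The dienylboronic acid released from 21 may protodeboronate or oligomerise faster than it cross-couples, and long exposure to aqueous phosphate may degrade the epoxy enone. The fallback avoids boron, water and base. It sets out from 19 and uses 10 and 13, which the route already holds. A Stille coupling of 19 with an excess of 10 (Pd2(dba)3, P(2-furyl)3, DMF, rt) should form C10–C11 and give (2E,4E)-N-(2-hydroxy-5-oxocyclopent-1-en-1-yl)-5-(tributylstannyl)penta-2,4-dienamide F1. Iododestannylation (I2, CH2Cl2, 0 °C) should give (2E,4E)-N-(2-hydroxy-5-oxocyclopent-1-en-1-yl)-5-iodopenta-2,4-dienamide F2 with retention of geometry. A neutral Stille coupling of F2 with 13 (PdCl2(MeCN)2, DMF, rt, dark) then forms C8–C9 and comes back to the route at 23.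

2. Step 5. With the new N-dienoyl substrate the ion-pair-controlled peroxide addition may show poor or reversed facial selectivity, or the base may erode the material. The fallback moves the epoxidation to a simple carbamate, the substrate type on which this phase-transfer epoxidation has been demonstrated, and brings in the acyl group afterwards. It sets out from 5. Boc2O in THF should give tert-butyl (2,5-dimethoxyphenyl)carbamate F3. PhI(OAc)2 in MeOH should give tert-butyl (6,6-dimethoxy-3-oxocyclohexa-1,4-dien-1-yl)carbamate F4. The same t-BuOOH/NaOH/N-benzylcinchonidinium chloride epoxidation with recrystallisation should give tert-butyl [(1R,6S)-2,2-dimethoxy-5-oxo-7-oxabicyclo[4.1.0]hept-3-en-3-yl]carbamate F5. N-acylation with acid chloride 6 (LiOt-Bu, THF, −78 °C) should give the N-Boc imide tert-butyl [(2E,4E)-5-cyclohexylpenta-2,4-dienoyl][(1R,6S)-2,2-dimethoxy-5-oxo-7-oxabicyclo[4.1.0]hept-3-en-3-yl]carbamate F6. Selective removal of the Boc group from the imide (Mg(ClO4)2, MeCN, 40 °C) comes back to the route at 9.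

3. Step 6. N-Deprotonation lowers the electrophilicity of the ketone, and the stannylvinyllithium cannot be warmed to compensate, so the 1,2-addition may stall or lose facial selectivity. The fallback uses a thermally robust two-carbon nucleophile and installs tin afterwards. It sets out from 9. Excess ethynylmagnesium bromide (THF, −20 → 20 °C) should add anti to the epoxide and give the ethynyl carbinol (2E,4E)-5-cyclohexyl-N-[(1R,5S,6S)-5-ethynyl-5-hydroxy-2,2-dimethoxy-7-oxabicyclo[4.1.0]hept-3-en-3-yl]penta-2,4-dienamide F7. Palladium-catalysed syn-hydrostannylation (Bu3SnH, PdCl2(PPh3)2, THF, 0 °C) should place tin at the unhindered terminal carbon with E geometry; at the ketal stage no enone is present to be reduced. This comes back to the route at 12.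

**Further compounds**

F1 | step 11 | (2E,4E)-N-(2-hydroxy-5-oxocyclopent-1-en-1-yl)-5-(tributylstannyl)penta-2,4-dienamide | CCCC[Sn](CCCC)(CCCC)/C=C/C=C/C(=O)NC1=C(O)CCC1=O
F2 | step 11 | (2E,4E)-N-(2-hydroxy-5-oxocyclopent-1-en-1-yl)-5-iodopenta-2,4-dienamide | I/C=C/C=C/C(=O)NC1=C(O)CCC1=O
F3 | step 5 | tert-butyl (2,5-dimethoxyphenyl)carbamate | COc1ccc(OC)c(NC(=O)OC(C)(C)C)c1
F4 | step 5 | tert-butyl (6,6-dimethoxy-3-oxocyclohexa-1,4-dien-1-yl)carbamate | CC(C)(C)OC(=O)NC1=CC(=O)C=CC1(OC)OC
F5 | step 5 | tert-butyl [(1R,6S)-2,2-dimethoxy-5-oxo-7-oxabicyclo[4.1.0]hept-3-en-3-yl]carbamate | CC(C)(C)OC(=O)NC1=CC(=O)[C@H]2O[C@H]2C1(OC)OC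
F6 | step 5 | tert-butyl [(2E,4E)-5-cyclohexylpenta-2,4-dienoyl][(1R,6S)-2,2-dimethoxy-5-oxo-7-oxabicyclo[4.1.0]hept-3-en-3-yl]carbamate | O=C(/C=C/C=C/C1CCCCC1)N(C(=O)OC(C)(C)C)C1=CC(=O)[C@H]2O[C@H]2C1(OC)OC
F7 | step 6 | (2E,4E)-5-cyclohexyl-N-[(1R,5S,6S)-5-ethynyl-5-hydroxy-2,2-dimethoxy-7-oxabicyclo[4.1.0]hept-3-en-3-yl]penta-2,4-dienamide | O=C(/C=C/C=C/C1CCCCC1)NC1=C[C@](O)(C#C)[C@H]2O[C@H]2C1(OC)OC
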